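Everything rests on disconnecting the side chain at C2″, the stereogenic CH of the lavandulyl group on C8 of ring A, which is bonded to three unlike carbon groups: C1″H2 (benzylic, on C8), the isopropenyl carbon and C3″H2 of the prenyl arm. The key step forges C1″–C2″ and C2″–isopropenyl in one flask through two successive stereospecific boron-to-carbon migrations: a sparteine-lithiated homoprenyl carbamate inserts into a ring A benzylic boronic ester, and the secondary boronate formed is olefinated with isopropenyllithium. The precursor is a phloroglucinol core bearing prenyl at C6, CH2Bpin at C8, MOM ethers on O5 and O7, a THP acetal on O1 and hydrogen at C4a.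

Key step: step 7

Remarks on the chemistry (assumptions)
- Numbering: flavanone numbering is used for ring A (O1, C4a, C5–C8, C8a); C1″, C2″ and C3″ are the benzylic CH2, the methine and the prenyl CH2 of the lavandulyl chain.
- Protecting groups on O1: a triisopropylsilyl ether shields both neighbouring ring carbons (C8 and C4a) from metalation. It is therefore used only once, to steer the first metalation to C6, and is then exchanged for a THP acetal. The acetal makes C8 and later C4a cooperatively activated metalation sites and is removed by mild acid while the MOM ethers stay, so only O1 can close the pyranone ring.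
- The benzylic boronate is made in one operation by trapping the aryllithium with the chloromethyl boronate.
- The THP acetal carbon is not controlled: 11, 13, 14 and 15 are racemic, and 21, 22, 24, 25, 26, 28 and 29 are pairs of acetal epimers of uniform C2″ configuration, written without a descriptor at that carbon. The pairs merge at 30, where the selectivity of step 7 can be measured.
- Step 12: the S ligand antipode is predicted by analogy with cyclic enones. If a test on a simple chromone shows delivery to the Si face of C2, the R antipode is used.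

Step 1
Reactants: 1 phloroglucinol; 2 chloromethyl methyl ether
Product: 3 bis-MOM phenol [3,5-bis(methoxymethoxy)phenol]
Conditions: 2 (2.0 equiv), i-Pr2NEt (2.2 equiv), THF–DMF, 0 °C → rt; chromatography
Reagents that add atoms: chloromethyl methyl ether (2), COCCl
Why: O-alkylation (MOM protection) of the symmetric triol with two equivalents of electrophile should give the bis-acetal as the main component of a separable statistical mixture.

Step 2
Reactants: 3 bis-MOM phenol; 4 chlorotriisopropylsilane
Product: 5 TIPS ether [[3,5-bis(methoxymethoxy)phenoxy]triisopropylsilane]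
Conditions: 4, imidazole, DMF, rt
Reagents that add atoms: chlorotriisopropylsilane (4), CC(C)[Si](Cl)(C(C)C)C(C)C
Why: Silyl ether formation at the remaining phenol installs a bulky, non-coordinating group that blocks both of its neighbouring ring positions against metalation.

Step 3
Reactants: 5 TIPS ether; 6 prenyl bromide
Product: 9 prenylated phenol [3,5-bis(methoxymethoxy)-4-(3-methylbut-2-en-1-yl)phenol], via aryllithium 7 (not isolated), via silyl ether 8 (not isolated)
Conditions: n-BuLi (1.1 equiv), THF, 0 °C; CuI (10 mol %), 6 (0.95 equiv), −78 °C → rt; TBAF (1.5 equiv), 0 °C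
Reagents that add atoms: prenyl bromide (6), CC(C)=CCBr
Why: Directed ortho-metalation can only take place between the two MOM ethers because the silyl ether shields its neighbours, copper-catalysed alkylation of the aryllithium at the primary carbon of the limiting allylic bromide gives the prenyl arene, and fluoride then cleaves the Si–O bond in the same flask.

Step 4
Reactants: 9 prenylated phenol; 10 3,4-dihydro-2H-pyran
Product: 11 THP ether [2-[3,5-bis(methoxymethoxy)-4-(3-methylbut-2-en-1-yl)phenoxy]tetrahydro-2H-pyran]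
Conditions: 10 (3 equiv), PPTS (cat.), CH2Cl2, rt
Reagents that add atoms: 3,4-dihydro-2H-pyran (10), C1=COCCC1
Why: Acid-catalysed addition of the phenol to the enol ether (tetrahydropyranylation) replaces the shielding silyl group by a lithium-coordinating acetal that is far more acid-labile than the MOM ethers.

Step 5
Reactants: 11 THP ether; 12 2-(chloromethyl)-4,4,5,5-tetramethyl-1,3,2-dioxaborolane
Product: 15 ring A benzylic boronate [2-{[2,4-bis(methoxymethoxy)-3-(3-methylbut-2-en-1-yl)-6-(tetrahydro-2H-pyran-2-yloxy)phenyl]methyl}-4,4,5,5-tetramethyl-1,3,2-dioxaborolane], via aryllithium 13 (not isolated), via chloromethylboronate complex 14 (not isolated)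
Conditions: n-BuLi (1.1 equiv), THF, 0 °C; 12 (1.2 equiv), −78 °C → rt
Reagents that add atoms: 2-(chloromethyl)-4,4,5,5-tetramethyl-1,3,2-dioxaborolane (12), ClCB1OC(C)(C)C(C)(C)O1
Why: Directed ortho-metalation now occurs at either of the two equivalent C–H positions flanked by the THP and a MOM acetal, and the aryllithium adds to boron to give an ate complex whose 1,2-aryl shift with loss of chloride (Matteson-type homologation) delivers the benzylic boronic ester.

Step 6
Reactants: 16 4-methylpent-3-en-1-ol; 17 N,N-diisopropylcarbamoyl chloride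
Product: 18 homoprenyl carbamate [4-methylpent-3-en-1-yl N,N-diisopropylcarbamate]
Conditions: 17 (1.2 equiv), Et3N, CH2Cl2, reflux
Reagents that add atoms: N,N-diisopropylcarbamoyl chloride (17), CC(C)N(C(C)C)C(=O)Cl
Why: O-Carbamoylation of the primary alcohol gives the Hoppe-type carbamate whose carbonyl group directs and stabilises α-lithiation.

Step 7
Reactants: 15 ring A benzylic boronate; 18 homoprenyl carbamate; 19 2-bromopropene
Product: 26 lavandulyl arene [2-{3,5-bis(methoxymethoxy)-2-[(2R)-5-methyl-2-(prop-1-en-2-yl)hex-4-en-1-yl]-4-(3-methylbut-2-en-1-yl)phenoxy}tetrahydro-2H-pyran], via lithiated carbamate 20 (not isolated), via boronate complex 21 (not isolated), via secondary boronic ester 22 (not isolated), via isopropenyllithium 23 (not isolated), via alkenylboronate complex 24 (not isolated), via iodoalkyl boronic ester 25 (not isolated)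
Conditions: 18 (1.3 equiv), s-BuLi, (−)-sparteine, Et2O, −78 °C, 5 h; 15, −78 °C then reflux, 16 h; solvent to THF; 23 [from 19 (2.2 equiv), t-BuLi (4.4 equiv), −78 °C], −78 °C; I2 (2.2 equiv, in THF), −78 °C; NaOMe/MeOH, −78 → 0 °C; aq. Na2S2O3
Reagents that add atoms: homoprenyl carbamate (18), CC(C)=CCCOC(=O)N(C(C)C)C(C)C; 2-bromopropene (19), C=C(C)Br
Why: s-BuLi/(−)-sparteine removes the pro-S α-proton of 18 to give a configurationally stable, carbamate-chelated organolithium that adds to boron of 15 with retention; on warming, the benzyl group migrates from boron to carbon anti to the departing carbamate (inversion), forming C1″–C2″ and the R boronic ester 22. Isopropenyllithium then forms a second ate complex, iodine activates its alkene, the secondary alkyl group shifts from boron to the alkenyl carbon with retention, and methoxide triggers anti elimination of boron and iodide, forming the C2″–isopropenyl bond. The closest known reaction type is the sparteine-mediated lithiation–borylation of primary carbamates followed by Zweifel olefination of the resulting secondary pinacol boronic ester. No ring is closed; the one new stereocentre is controlled by the diamine antipode and relayed through three stereospecific events (retentive borylation, invertive 1,2-shift, retentive Zweifel shift), so (−)-sparteine should give the R centre. The step needs chemoselectivity for boron over the electron-rich ring (free C4a–H) and the three alkenes; this is secured by running all organolithium and iodine additions at −78 °C, by matching the iodine charge to the alkenyllithium, and by the absence of any enolisable or allyl-metal intermediate that could isomerise the skipped diene.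

Step 8
Reactants: 26 lavandulyl arene; 27 N-methoxy-N-methylacetamide
Product: 30 hydroxy ketone [1-{2-hydroxy-4,6-bis(methoxymethoxy)-3-[(2R)-5-methyl-2-(prop-1-en-2-yl)hex-4-en-1-yl]-5-(3-methylbut-2-en-1-yl)phenyl}ethan-1-one], via aryllithium 28 (not isolated), via THP ketone 29 (not isolated)
Conditions: n-BuLi (1.2 equiv), THF, 0 °C; 27 (1.5 equiv), −78 → 0 °C; MeOH, TsOH·H2O (to pH ≈ 3), rt
Reagents that add atoms: N-methoxy-N-methylacetamide (27), CC(=O)N(C)OC
Why: Directed ortho-metalation at the last ring C–H (C4a, held between a MOM and the THP acetal) is followed by Weinreb ketone synthesis through a chelated tetrahedral intermediate, and methanolic acid then cleaves only the much more labile THP acetal to unmask the O1 phenol.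

Step 9
Reactants: 30 hydroxy ketone; 31 N,N-dimethylformamide dimethyl acetal
Product: 33 chromone [5,7-bis(methoxymethoxy)-8-[(2R)-5-methyl-2-(prop-1-en-2-yl)hex-4-en-1-yl]-6-(3-methylbut-2-en-1-yl)-4H-chromen-4-one], via enaminone 32 (not isolated)
Conditions: 31 (3 equiv), toluene, 90 °C; evaporate; AcOH–EtOH, 60 °C
Reagents that add atoms: N,N-dimethylformamide dimethyl acetal (31), COC(OC)N(C)C
Why: Condensation of the methyl ketone with the amide acetal gives the enaminone, and intramolecular conjugate addition–elimination by the only free phenol (enaminone route to chromones) closes the pyranone on O1, which fixes lavandulyl at C8 and prenyl at C6.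

Step 10
Reactants: 34 4-bromoresorcinol; 2 chloromethyl methyl ether
Product: 35 ring B bromide [1-bromo-2,4-bis(methoxymethoxy)benzene]
Conditions: 2 (2.4 equiv), i-Pr2NEt, CH2Cl2, 0 °C → rt
Reagents that add atoms: chloromethyl methyl ether (2), COCCl
Why: Double O-alkylation (MOM protection) gives ring B in the same protecting group as ring A, so that one final operation unmasks all four phenols.

Step 11
Reactants: 35 ring B bromide; 36 triisopropyl borate
Product: 38 ring B boronic acid [[2,4-bis(methoxymethoxy)phenyl]boronic acid], via aryllithium 37 (not isolated)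
Conditions: n-BuLi (1.05 equiv), THF, −78 °C; 36 (1.5 equiv), −78 °C → rt; 1 M HCl to pH 5
Reagents that add atoms: triisopropyl borate (36), CC(C)OB(OC(C)C)OC(C)C; water, O
Why: Bromine–lithium exchange is faster than any directed metalation and fixes the metal at C1′, and borylation with the trialkyl borate followed by mild hydrolysis gives the boronic acid.

Step 12
Reactants: 33 chromone; 38 ring B boronic acid
Product: 39 protected flavanone [(2S)-2-[2,4-bis(methoxymethoxy)phenyl]-5,7-bis(methoxymethoxy)-8-[(2R)-5-methyl-2-(prop-1-en-2-yl)hex-4-en-1-yl]-6-(3-methylbut-2-en-1-yl)-2,3-dihydro-4H-chromen-4-one]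
Conditions: 38 (3 equiv), [Rh(OH)(cod)]2 (3 mol %), (S)-MeO-F12-BIPHEP (7 mol %), toluene–H2O, 30 °C
Reagents that add atoms: ring B boronic acid (38), COCOc1ccc(B(O)O)c(OCOC)c1
Why: Rhodium-catalysed asymmetric 1,4-addition of the arylboronic acid to the chromone (Hayashi–Miyaura reaction) proceeds by transmetalation, enantioface-selective insertion of C2=C3 into the Rh–aryl bond and protonolysis, with the ligand antipode chosen to deliver the aryl group to the Re face of C2 (2S) and the remote C2″ centre expected to have no influence.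

Step 13
Reactants: 39 protected flavanone
Product: 40 Kushenol B [(2S)-2-(2,4-dihydroxyphenyl)-5,7-dihydroxy-8-[(2R)-5-methyl-2-(prop-1-en-2-yl)hex-4-en-1-yl]-6-(3-methylbut-2-en-1-yl)-2,3-dihydro-4H-chromen-4-one]
Conditions: 3 M aq. HCl–MeOH (1:4), 40 °C, stopped at full conversion
Reagents that add atoms: none
Why: Acid-catalysed acetal exchange with methanol removes all four MOM ethers, and the mild, base-free conditions should leave C2 (no retro-oxa-Michael opening) and the prenyl and isopropenyl alkenes (no chroman formation with neighbouring phenols) untouched.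

Compound list
1 | phloroglucinol | Oc1cc(O)cc(O)c1 | starting material
2 | chloromethyl methyl ether | COCCl | starting material
3 | 3,5-bis(methoxymethoxy)phenol | COCOc1cc(O)cc(OCOC)c1 | intermediate
4 | chlorotriisopropylsilane | CC(C)[Si](Cl)(C(C)C)C(C)C | starting material
5 | [3,5-bis(methoxymethoxy)phenoxy]triisopropylsilane | COCOc1cc(OCOC)cc(O[Si](C(C)C)(C(C)C)C(C)C)c1 | intermediate
6 | prenyl bromide (1-bromo-3-methylbut-2-ene) | CC(C)=CCBr | starting material
7 | [2,6-bis(methoxymethoxy)-4-(triisopropylsilyloxy)phenyl]lithium | [Li]c1c(OCOC)cc(O[Si](C(C)C)(C(C)C)C(C)C)cc1OCOC | intermediate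
8 | [3,5-bis(methoxymethoxy)-4-(3-methylbut-2-en-1-yl)phenoxy]triisopropylsilane | CC(C)=CCc1c(OCOC)cc(O[Si](C(C)C)(C(C)C)C(C)C)cc1OCOC | intermediate
9 | 3,5-bis(methoxymethoxy)-4-(3-methylbut-2-en-1-yl)phenol | CC(C)=CCc1c(OCOC)cc(O)cc1OCOC | intermediate
10 | 3,4-dihydro-2H-pyran | C1=COCCC1 | starting material
11 | 2-[3,5-bis(methoxymethoxy)-4-(3-methylbut-2-en-1-yl)phenoxy]tetrahydro-2H-pyran (racemic) | CC(C)=CCc1c(OCOC)cc(OC2CCCCO2)cc1OCOC | intermediate
12 | 2-(chloromethyl)-4,4,5,5-tetramethyl-1,3,2-dioxaborolane | ClCB1OC(C)(C)C(C)(C)O1 | starting material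
13 | [2,4-bis(methoxymethoxy)-3-(3-methylbut-2-en-1-yl)-6-(tetrahydro-2H-pyran-2-yloxy)phenyl]lithium | [Li]c1c(OC2CCCCO2)cc(OCOC)c(CC=C(C)C)c1OCOC | intermediate
14 | lithium aryl(chloromethyl)(pinacolato)borate from 13 and 12 | [Li+].ClC[B-]1(c2c(OC3CCCCO3)cc(OCOC)c(CC=C(C)C)c2OCOC)OC(C)(C)C(C)(C)O1 | intermediate
15 | 2-{[2,4-bis(methoxymethoxy)-3-(3-methylbut-2-en-1-yl)-6-(tetrahydro-2H-pyran-2-yloxy)phenyl]methyl}-4,4,5,5-tetramethyl-1,3,2-dioxaborolane (key-step precursor) | CC1(C)OB(Cc2c(OCOC)c(CC=C(C)C)c(OCOC)cc2OC2CCCCO2)OC1(C)C | intermediate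
16 | 4-methylpent-3-en-1-ol | CC(C)=CCCO | starting material
17 | N,N-diisopropylcarbamoyl chloride | CC(C)N(C(C)C)C(=O)Cl | starting material
18 | 4-methylpent-3-en-1-yl N,N-diisopropylcarbamate | CC(C)=CCCOC(=O)N(C(C)C)C(C)C | intermediate
19 | 2-bromopropene | C=C(C)Br | starting material
20 | (1S)-1-lithio-4-methylpent-3-en-1-yl N,N-diisopropylcarbamate, (−)-sparteine complex | CC(C)=CC[C@H]([Li])OC(=O)N(C(C)C)C(C)C | intermediate
21 | lithium boronate complex of 20 and 15 (S at the carbamate-bearing carbon) | [Li+].CC(C)=CC[C@H]([B-]1(Cc2c(OCOC)c(CC=C(C)C)c(OCOC)cc2OC2CCCCO2)OC(C)(C)C(C)(C)O1)OC(=O)N(C(C)C)C(C)C | intermediate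
22 | 2-[(2R)-1-aryl-5-methylhex-4-en-2-yl]-4,4,5,5-tetramethyl-1,3,2-dioxaborolane (aryl as in 15) | CC1(C)OB([C@H](CC=C(C)C)Cc2c(OCOC)c(CC=C(C)C)c(OCOC)cc2OC2CCCCO2)OC1(C)C | intermediate
23 | isopropenyllithium | C=C(C)[Li] | intermediate
24 | lithium isopropenyl boronate complex of 22 | [Li+].C=C(C)[B-]1([C@H](CC=C(C)C)Cc2c(OCOC)c(CC=C(C)C)c(OCOC)cc2OC2CCCCO2)OC(C)(C)C(C)(C)O1 | intermediate
25 | β-iodoalkyl boronic ester (both epimers at the boron-bearing carbon, R at C2″) | ICC(C)(B1OC(C)(C)C(C)(C)O1)[C@H](CC=C(C)C)Cc1c(OCOC)c(CC=C(C)C)c(OCOC)cc1OC1CCCCO1 | intermediate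
26 | 2-{3,5-bis(methoxymethoxy)-2-[(2R)-5-methyl-2-(prop-1-en-2-yl)hex-4-en-1-yl]-4-(3-methylbut-2-en-1-yl)phenoxy}tetrahydro-2H-pyran (key-step product) | C=C(C)[C@H](CC=C(C)C)Cc1c(OCOC)c(CC=C(C)C)c(OCOC)cc1OC1CCCCO1 | intermediate
27 | N-methoxy-N-methylacetamide | CC(=O)N(C)OC | starting material
28 | C4a aryllithium of 26 | C=C(C)[C@H](CC=C(C)C)Cc1c(OCOC)c(CC=C(C)C)c(OCOC)c([Li])c1OC1CCCCO1 | intermediate
29 | 1-{2,4-bis(methoxymethoxy)-3-(3-methylbut-2-en-1-yl)-5-[(2R)-5-methyl-2-(prop-1-en-2-yl)hex-4-en-1-yl]-6-(tetrahydro-2H-pyran-2-yloxy)phenyl}ethan-1-one | C=C(C)[C@H](CC=C(C)C)Cc1c(OCOC)c(CC=C(C)C)c(OCOC)c(C(C)=O)c1OC1CCCCO1 | intermediate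
30 | 1-{2-hydroxy-4,6-bis(methoxymethoxy)-3-[(2R)-5-methyl-2-(prop-1-en-2-yl)hex-4-en-1-yl]-5-(3-methylbut-2-en-1-yl)phenyl}ethan-1-one | C=C(C)[C@H](CC=C(C)C)Cc1c(OCOC)c(CC=C(C)C)c(OCOC)c(C(C)=O)c1O | intermediate
31 | N,N-dimethylformamide dimethyl acetal | COC(OC)N(C)C | starting material
32 | (E)-3-(dimethylamino)-1-(aryl)prop-2-en-1-one (aryl as in 30) | C=C(C)[C@H](CC=C(C)C)Cc1c(OCOC)c(CC=C(C)C)c(OCOC)c(C(=O)/C=C/N(C)C)c1O | intermediate
33 | 5,7-bis(methoxymethoxy)-8-[(2R)-5-methyl-2-(prop-1-en-2-yl)hex-4-en-1-yl]-6-(3-methylbut-2-en-1-yl)-4H-chromen-4-one | C=C(C)[C@H](CC=C(C)C)Cc1c(OCOC)c(CC=C(C)C)c(OCOC)c2c(=O)ccoc12 | intermediate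
34 | 4-bromoresorcinol (4-bromobenzene-1,3-diol) | Oc1ccc(Br)c(O)c1 | starting material
35 | 1-bromo-2,4-bis(methoxymethoxy)benzene | COCOc1ccc(Br)c(OCOC)c1 | intermediate
36 | triisopropyl borate | CC(C)OB(OC(C)C)OC(C)C | starting material
37 | [2,4-bis(methoxymethoxy)phenyl]lithium | [Li]c1ccc(OCOC)cc1OCOC | intermediate
38 | [2,4-bis(methoxymethoxy)phenyl]boronic acid | COCOc1ccc(B(O)O)c(OCOC)c1 | intermediate
39 | (2S)-2-[2,4-bis(methoxymethoxy)phenyl]-5,7-bis(methoxymethoxy)-8-[(2R)-5-methyl-2-(prop-1-en-2-yl)hex-4-en-1-yl]-6-(3-methylbut-2-en-1-yl)-2,3-dihydro-4H-chromen-4-one | C=C(C)[C@H](CC=C(C)C)Cc1c(OCOC)c(CC=C(C)C)c(OCOC)c2c1O[C@H](c1ccc(OCOC)cc1OCOC)CC2=O | intermediate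
40 | Kushenol B, (2S)-2-(2,4-dihydroxyphenyl)-5,7-dihydroxy-8-[(2R)-5-methyl-2-(prop-1-en-2-yl)hex-4-en-1-yl]-6-(3-methylbut-2-en-1-yl)-2,3-dihydro-4H-chromen-4-one | C=C(C)[C@H](CC=C(C)C)Cc1c(O)c(CC=C(C)C)c(O)c2c1O[C@H](c1ccc(O)cc1O)CC2=O | target

Total step count: 13. Longest linear sequence: 10 steps (1, 2, 3, 4, 5, 7, 8, 9, 12, 13).

Steps most likely to fail

Step 7. The 1,2-shift of the first ate complex may stay incomplete, the lithiated carbamate may lose configuration before it is captured, or iodine may attack the electron-rich ring at C4a or a side-chain alkene during the olefination. The fallback takes the stereocentre from the chiral pool, sets out from 11 and comes back at 26. Lithiation of 11 as in step 5 and quenching with iodine gives the aryl iodide F1. (S)-Lavandulol F2, obtained by lipase resolution of commercial racemic lavandulol, is converted with I2, PPh3 and imidazole into (S)-lavandulyl iodide F3. Zinc insertion (Zn dust, LiCl, THF) gives lavandulylzinc iodide F4, and a Negishi sp3–sp2 coupling with F1 (Pd(OAc)2, CPhos, THF, rt) gives 26. The stereocentre is β to the metal and is not touched.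

Step 12. Insertion into the electron-rich chromone with its peri alkoxy group may be slow, the ortho-alkoxy boronic acid may protodeboronate faster than it transmetalates, and facial discrimination may be eroded by the ortho substituent or by base-induced opening of the product. The fallback builds the heterocycle by the chalcone route and resolves C2 afterwards; it sets out from 30 and 37 and comes back at 39. Aryllithium 37 is quenched with DMF to give 2,4-bis(methoxymethoxy)benzaldehyde F5. Claisen–Schmidt condensation of F5 with 30 (KOH, EtOH–H2O, rt) gives the 2′-hydroxychalcone F6. NaOAc in refluxing EtOH closes F6 by oxa-Michael addition to a mixture of 39 and its C2 epimer F7. A kinetic resolution by asymmetric transfer hydrogenation ([Cp*RhCl((R,R)-TsDPEN)], HCO2H–Et3N) is expected to reduce the 2R epimer selectively to the cis-flavan-4-ol F8, so that 39 is left and separated by chromatography.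

Step 8. Deprotonation may occur at the doubly activated prenyl methylene instead of the ring C–H, and the hindered aryllithium may enolise the Weinreb amide instead of adding to it. The fallback introduces the carbonyl carbon without an organolithium; it sets out from 26 and comes back at 30. PPTS in MeOH removes the THP group to give phenol F9. Magnesium-mediated ortho-formylation (MgCl2, Et3N, paraformaldehyde, THF, reflux) at the only free ortho position, C4a, gives salicylaldehyde F10. Excess MeMgBr gives the carbinol F11 as both epimers, and MnO2 oxidation gives 30.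

Further compounds
F1 | step 7 | 2-[4-iodo-3,5-bis(methoxymethoxy)-... aryl iodide: 2-[2-iodo-3,5-bis(methoxymethoxy)-4-(3-methylbut-2-en-1-yl)phenoxy]tetrahydro-2H-pyran | CC(C)=CCc1c(OCOC)cc(OC2CCCCO2)c(I)c1OCOC
F2 | step 7 | (S)-lavandulol, (2S)-5-methyl-2-(prop-1-en-2-yl)hex-4-en-1-ol | C=C(C)[C@H](CC=C(C)C)CO
F3 | step 7 | (S)-lavandulyl iodide, (2S)-1-iodo-5-methyl-2-(prop-1-en-2-yl)hex-4-ene | C=C(C)[C@H](CC=C(C)C)CI
F4 | step 7 | [(2S)-5-methyl-2-(prop-1-en-2-yl)hex-4-en-1-yl]zinc iodide | C=C(C)[C@H](CC=C(C)C)C[Zn]I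
F5 | step 12 | 2,4-bis(methoxymethoxy)benzaldehyde | COCOc1ccc(C=O)c(OCOC)c1
F6 | step 12 | (E)-3-[2,4-bis(methoxymethoxy)phenyl]-1-(aryl)prop-2-en-1-one (aryl as in 30) | C=C(C)[C@H](CC=C(C)C)Cc1c(OCOC)c(CC=C(C)C)c(OCOC)c(C(=O)/C=C/c2ccc(OCOC)cc2OCOC)c1O
F7 | step 12 | (2R)-epimer of 39 | C=C(C)[C@H](CC=C(C)C)Cc1c(OCOC)c(CC=C(C)C)c(OCOC)c2c1O[C@@H](c1ccc(OCOC)cc1OCOC)CC2=O
F8 | step 12 | (2R,4R)-cis-flavan-4-ol from F7 | C=C(C)[C@H](CC=C(C)C)Cc1c(OCOC)c(CC=C(C)C)c(OCOC)c2c1O[C@@H](c1ccc(OCOC)cc1OCOC)C[C@H]2O
F9 | step 8 | 3,5-bis(methoxymethoxy)-2-[(2R)-5-methyl-2-(prop-1-en-2-yl)hex-4-en-1-yl]-4-(3-methylbut-2-en-1-yl)phenol | C=C(C)[C@H](CC=C(C)C)Cc1c(OCOC)c(CC=C(C)C)c(OCOC)cc1O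
F10 | step 8 | 2-hydroxy-4,6-bis(methoxymethoxy)-3-[(2R)-5-methyl-2-(prop-1-en-2-yl)hex-4-en-1-yl]-5-(3-methylbut-2-en-1-yl)benzaldehyde | C=C(C)[C@H](CC=C(C)C)Cc1c(OCOC)c(CC=C(C)C)c(OCOC)c(C=O)c1O
F11 | step 8 | 1-(aryl)ethan-1-ol, both carbinol epimers (aryl as in 30) | C=C(C)[C@H](CC=C(C)C)Cc1c(OCOC)c(CC=C(C)C)c(OCOC)c(C(C)O)c1O
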